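Ring C (the resorcinol) carries chromone C2 on C1' and the pyranone-bearing CH2 on the neighbouring C6', with the C2' oxygen beside C1'. This ortho pair next to an oxygen is the signature of a 3-alkoxyaryne difunctionalisation. The route therefore inserts 3,5-bis(benzyloxy)benzyne, released from silyl triflate 5, into the C2–CH2 bond of tert-butyl (chromon-2-yl)acetate 10: the enolate carbon adds at C6', and the aryl anion at C1' transfers onto chromone C2. One operation thus forms the C1'–C2 biaryl bond and the C6'–CH2 bond, joining the finished rings A and B to ring C. The acetate arm then becomes the 4-hydroxy-2-pyranone through a dioxinone, before global debenzylation.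

Key step: step 6

Remark: rings are called A (benzo ring of the chromone), B (its pyranone ring), C (resorcinol ring; C1' bonded to chromone C2, oxygen on C2' and C4', CH2 on C6') and D (2-pyranone); the target has no stereocentre, so no stereocontrol is needed, and 1, 6 and 15 are taken as purchasable.

Step 1
Reactants: 1 3,5-bis(benzyloxy)phenol
Product: 2 3,5-bis(benzyloxy)-2-bromophenol
Conditions: NBS (1.0 equiv), CH2Cl2, −78 °C to 0 °C
Reagents that add atoms: N-bromosuccinimide, O=C1CCC(=O)N1Br
Why: Electrophilic aromatic bromination should go ortho to the free hydroxyl (and para to a benzyloxy group), because the hydroxyl delivers the reagent by hydrogen bonding at low temperature and the other site, between the two benzyloxy groups, is the more hindered one.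

Step 2
Reactants: 2 3,5-bis(benzyloxy)-2-bromophenol
Product: 5 3,5-bis(benzyloxy)-2-(trimethylsilyl)phenyl trifluoromethanesulfonate, via aryl trimethylsilyl ether 3 (not isolated), via lithium 2-silylphenoxide 4 (not isolated)
Conditions: HN(SiMe3)2, THF, 65 °C, then evaporation; n-BuLi (1.05 equiv), THF, −100 °C to −78 °C; Tf2O, −100 °C to rt
Reagents that add atoms: hexamethyldisilazane, C[Si](C)(C)N[Si](C)(C)C; trifluoromethanesulfonic anhydride, O=S(=O)(OS(=O)(=O)C(F)(F)F)C(F)(F)F
Why: O-Silylation followed by bromine–lithium exchange triggers the 1,3 O-to-C silyl shift (retro-Brook rearrangement), and the lithium phenoxide 4 so formed is O-sulfonylated by Tf2O, the standard entry to ortho-silyl aryl triflates as aryne precursors.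

Step 3
Reactants: 6 1-(2,4-dihydroxy-6-methylphenyl)ethan-1-one
Product: 7 1-[4-(benzyloxy)-2-hydroxy-6-methylphenyl]ethan-1-one
Conditions: BnBr (1.05 equiv), K2CO3, acetone, reflux
Reagents that add atoms: benzyl bromide, BrCc1ccccc1
Why: Williamson ether synthesis that should be selective for the 4-hydroxyl, because the 2-hydroxyl is held in a hydrogen bond to the acetyl carbonyl and is the less nucleophilic one.

Step 4
Reactants: 7 1-[4-(benzyloxy)-2-hydroxy-6-methylphenyl]ethan-1-one
Product: 9 7-(benzyloxy)-2,5-dimethyl-4H-chromen-4-one, via 1,3-diketone 8 (not isolated)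
Conditions: NaH (4 equiv), EtOAc, THF, reflux; aq. HCl work-up; crude 8, cat. conc. HCl, MeOH, 50 °C
Reagents that add atoms: ethyl acetate, CCOC(C)=O
Why: Claisen condensation of the ketone enolate with ethyl acetate gives the 1,3-diketone 8, and acid-catalysed cyclodehydration of its ortho-hydroxyaryl diketone unit closes ring B as the 2-methylchromone (classical chromone synthesis).

Step 5
Reactants: 9 7-(benzyloxy)-2,5-dimethyl-4H-chromen-4-one
Product: 10 tert-butyl 2-[7-(benzyloxy)-5-methyl-4-oxo-4H-chromen-2-yl]acetate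
Conditions: LiN(iPr)2 (2.2 equiv), THF, −78 °C; Boc2O (1.1 equiv), −78 °C to 0 °C; aq. NH4Cl
Reagents that add atoms: di-tert-butyl dicarbonate, CC(C)(C)OC(=O)OC(=O)OC(C)(C)C
Why: Vinylogous enolate C-acylation, in which LiN(iPr)2 removes a proton from the 2-methyl group (the γ-position of the pyranone enone, whereas the 5-methyl group would require dearomatisation of ring A) and the extended enolate is acylated at its exocyclic carbon by Boc2O, the second equivalent of base taking up the more acidic product.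

Step 6
Reactants: 5 3,5-bis(benzyloxy)-2-(trimethylsilyl)phenyl trifluoromethanesulfonate; 10 tert-butyl 2-[7-(benzyloxy)-5-methyl-4-oxo-4H-chromen-2-yl]acetate
Product: 13 tert-butyl 2-{3,5-bis(benzyloxy)-2-[7-(benzyloxy)-5-methyl-4-oxo-4H-chromen-2-yl]phenyl}acetate, via 3,5-bis(benzyloxy)benzyne 11 (not isolated), via spiro-benzocyclobutene enolate 12 (not isolated)
Conditions: 5 (1.3 equiv), KF (3 equiv), 18-crown-6 (3 equiv), THF, 0 °C to rt
Reagents that add atoms: none
Why: Proposed new method: fluoride releases benzyne 11 from 5 and deprotonates 10, whose extended enolate should add through its exocyclic carbon to the aryne carbon remote from the neighbouring benzyloxy group (future C6'), the usual sense for 3-alkoxyarynes because it puts the aryl anion on C1' beside the inductively stabilising C–O bond. This aryl anion should add to chromone C2, the vinylogous acyl carbon, by a 4-exo-trig conjugate addition to give spiro enolate 12, which fragments by cleavage of the C2–CH bond (strain release, return of the chromone, ester-stabilised benzylic carbanion) and is protonated by a further molecule of 10 to give 13. The closest known reaction type is the acyl-alkylation of arynes, the insertion into the C(acyl)–C(α) bond of β-ketoesters and malonates; here the acyl acceptor is the vinylogous ester carbon of a chromone, which has not been shown. No ring of 13 is closed (the four-membered ring of 12 closes 4-exo-trig and reopens) and no stereocentre is formed, the two centres of 12 being lost on fragmentation. The step needs chemoselectivity for C2 over the ester carbonyl and over plain protonation of the aryl anion (α-arylation): the tert-butyl ester is a hindered acyl acceptor, the C4 carbonyl lies trans to the side chain across C2=C3 and cannot be reached, and aprotic THF leaves 10 as the only proton source. Loss of the ring A aryloxide from 12 would be reversible by oxa-Michael re-closure, so the irreversible C–C fragmentation should drain the mixture towards 13.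

Step 7
Reactants: 13 tert-butyl 2-{3,5-bis(benzyloxy)-2-[7-(benzyloxy)-5-methyl-4-oxo-4H-chromen-2-yl]phenyl}acetate
Product: 14 2-{3,5-bis(benzyloxy)-2-[7-(benzyloxy)-5-methyl-4-oxo-4H-chromen-2-yl]phenyl}acetic acid
Conditions: CF3CO2H, CH2Cl2 (1:4), 0 °C to rt
Reagents that add atoms: none
Why: Acidolysis of the tert-butyl ester (E1 loss of 2-methylpropene) should leave the aryl benzyl ethers and the chromone untouched at this acid strength and temperature.

Step 8
Reactants: 14 2-{3,5-bis(benzyloxy)-2-[7-(benzyloxy)-5-methyl-4-oxo-4H-chromen-2-yl]phenyl}acetic acid; 15 2,2,6-trimethyl-4H-1,3-dioxin-4-one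
Product: 17 6-(3-{3,5-bis(benzyloxy)-2-[7-(benzyloxy)-5-methyl-4-oxo-4H-chromen-2-yl]phenyl}-2-oxopropyl)-2,2-dimethyl-4H-1,3-dioxin-4-one, via acyl imidazole 16 (not isolated)
Conditions: CDI, THF, rt; added to 15 (3 equiv) pre-treated with LiN(iPr)2 (3 equiv), THF, −78 °C, then −78 °C to −40 °C; aq. NH4Cl
Reagents that add atoms: none
Why: Vinylogous Claisen condensation in which acyl imidazole 16 acylates the γ-carbon of the lithium dienolate of 15, used in excess because the β-keto-dioxinone product is deprotonated as it forms, while the 2-arylchromone is a poor Michael acceptor at −78 °C.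

Step 9
Reactants: 17 6-(3-{3,5-bis(benzyloxy)-2-[7-(benzyloxy)-5-methyl-4-oxo-4H-chromen-2-yl]phenyl}-2-oxopropyl)-2,2-dimethyl-4H-1,3-dioxin-4-one
Product: 19 6-({3,5-bis(benzyloxy)-2-[7-(benzyloxy)-5-methyl-4-oxo-4H-chromen-2-yl]phenyl}methyl)-4-hydroxy-2H-pyran-2-one, via acylketene 18 (not isolated)
Conditions: toluene, 110 °C
Reagents that add atoms: none
Why: Retro-hetero-Diels–Alder loss of acetone should give acylketene 18, whose ketene carbon is captured intramolecularly by the enol oxygen of the 5-ketone, closing ring D as the 4-hydroxy-2-pyranone.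

Step 10
Reactants: 19 6-({3,5-bis(benzyloxy)-2-[7-(benzyloxy)-5-methyl-4-oxo-4H-chromen-2-yl]phenyl}methyl)-4-hydroxy-2H-pyran-2-one
Product: 20 4-hydroxy-6-{[3,5-dihydroxy-2-(7-hydroxy-5-methyl-4-oxo-4H-chromen-2-yl)phenyl]methyl}-2H-pyran-2-one
Conditions: BCl3 (excess), C6HMe5 (pentamethylbenzene, 9 equiv), CH2Cl2, −78 °C to −40 °C; MeOH quench
Reagents that add atoms: none
Why: Lewis-acid cleavage of the three aryl benzyl ethers by BCl3, with pentamethylbenzene as a non-basic benzyl cation scavenger that should prevent C-benzylation of the electron-rich rings, while the lactone, the chromone and the diarylmethane-type CH2 are inert at low temperature.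

Compound list
1 | 3,5-bis(benzyloxy)phenol | Oc1cc(OCc2ccccc2)cc(OCc2ccccc2)c1 | starting material
2 | 3,5-bis(benzyloxy)-2-bromophenol | Oc1cc(OCc2ccccc2)cc(OCc2ccccc2)c1Br | intermediate
3 | [3,5-bis(benzyloxy)-2-bromophenoxy]trimethylsilane | C[Si](C)(C)Oc1cc(OCc2ccccc2)cc(OCc2ccccc2)c1Br | intermediate
4 | lithium 3,5-bis(benzyloxy)-2-(trimethylsilyl)phenoxide | [Li+].[O-]c1cc(OCc2ccccc2)cc(OCc2ccccc2)c1[Si](C)(C)C | intermediate
5 | 3,5-bis(benzyloxy)-2-(trimethylsilyl)phenyl trifluoromethanesulfonate | C[Si](C)(C)c1c(OCc2ccccc2)cc(OCc2ccccc2)cc1OS(=O)(=O)C(F)(F)F | intermediate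
6 | 1-(2,4-dihydroxy-6-methylphenyl)ethan-1-one | CC(=O)c1c(C)cc(O)cc1O | starting material
7 | 1-[4-(benzyloxy)-2-hydroxy-6-methylphenyl]ethan-1-one | CC(=O)c1c(C)cc(OCc2ccccc2)cc1O | intermediate
8 | 1-[4-(benzyloxy)-2-hydroxy-6-methylphenyl]butane-1,3-dione | CC(=O)CC(=O)c1c(C)cc(OCc2ccccc2)cc1O | intermediate
9 | 7-(benzyloxy)-2,5-dimethyl-4H-chromen-4-one | Cc1cc(=O)c2c(C)cc(OCc3ccccc3)cc2o1 | intermediate
10 | tert-butyl 2-[7-(benzyloxy)-5-methyl-4-oxo-4H-chromen-2-yl]acetate | CC(C)(C)OC(=O)Cc1cc(=O)c2c(C)cc(OCc3ccccc3)cc2o1 | intermediate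
11 | 3,5-bis(benzyloxy)benzyne (1,2-didehydro-3,5-bis(benzyloxy)benzene) | C1#CC(OCc2ccccc2)=CC(OCc2ccccc2)=C1 | intermediate
12 | potassium enolate of the spiro adduct in which a benzocyclobutene (carrying the tert-butyl ester on its CH) is spiro-joined at chromanone C2; transient mixture of diastereomers | [K+].CC(C)(C)OC(=O)C1c2cc(OCc3ccccc3)cc(OCc3ccccc3)c2C12C=C([O-])c1c(C)cc(OCc3ccccc3)cc1O2 | intermediate
13 | tert-butyl 2-{3,5-bis(benzyloxy)-2-[7-(benzyloxy)-5-methyl-4-oxo-4H-chromen-2-yl]phenyl}acetate | CC(C)(C)OC(=O)Cc1cc(OCc2ccccc2)cc(OCc2ccccc2)c1-c1cc(=O)c2c(C)cc(OCc3ccccc3)cc2o1 | intermediate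
14 | 2-{3,5-bis(benzyloxy)-2-[7-(benzyloxy)-5-methyl-4-oxo-4H-chromen-2-yl]phenyl}acetic acid | OC(=O)Cc1cc(OCc2ccccc2)cc(OCc2ccccc2)c1-c1cc(=O)c2c(C)cc(OCc3ccccc3)cc2o1 | intermediate
15 | 2,2,6-trimethyl-4H-1,3-dioxin-4-one | CC1=CC(=O)OC(C)(C)O1 | starting material
16 | 1-({3,5-bis(benzyloxy)-2-[7-(benzyloxy)-5-methyl-4-oxo-4H-chromen-2-yl]phenyl}acetyl)-1H-imidazole | O=C(Cc1cc(OCc2ccccc2)cc(OCc2ccccc2)c1-c1cc(=O)c2c(C)cc(OCc3ccccc3)cc2o1)n1ccnc1 | intermediate
17 | 6-(3-{3,5-bis(benzyloxy)-2-[7-(benzyloxy)-5-methyl-4-oxo-4H-chromen-2-yl]phenyl}-2-oxopropyl)-2,2-dimethyl-4H-1,3-dioxin-4-one | CC1(C)OC(=O)C=C(CC(=O)Cc2cc(OCc3ccccc3)cc(OCc3ccccc3)c2-c2cc(=O)c3c(C)cc(OCc4ccccc4)cc3o2)O1 | intermediate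
18 | 6-{3,5-bis(benzyloxy)-2-[7-(benzyloxy)-5-methyl-4-oxo-4H-chromen-2-yl]phenyl}hex-1-ene-1,3,5-trione (acylketene) | O=C=CC(=O)CC(=O)Cc1cc(OCc2ccccc2)cc(OCc2ccccc2)c1-c1cc(=O)c2c(C)cc(OCc3ccccc3)cc2o1 | intermediate
19 | 6-({3,5-bis(benzyloxy)-2-[7-(benzyloxy)-5-methyl-4-oxo-4H-chromen-2-yl]phenyl}methyl)-4-hydroxy-2H-pyran-2-one | O=c1cc(O)cc(Cc2cc(OCc3ccccc3)cc(OCc3ccccc3)c2-c2cc(=O)c3c(C)cc(OCc4ccccc4)cc3o2)o1 | intermediate
20 | 4-hydroxy-6-{[3,5-dihydroxy-2-(7-hydroxy-5-methyl-4-oxo-4H-chromen-2-yl)phenyl]methyl}-2H-pyran-2-one | Cc1cc(O)cc2oc(-c3c(O)cc(O)cc3Cc3cc(O)cc(=O)o3)cc(=O)c12 | target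

Total step count: 10 steps.
Longest linear sequence: 8 steps (6 to 20 through steps 3, 4, 5, 6, 7, 8, 9 and 10).

Steps most likely to fail

Step 6 (proposed new method): the aryl anion may be protonated before it closes onto chromone C2, which would leave plain α-arylation of 10, or it may attack the ester carbonyl instead of C2. The fallback uses known chemistry, sets out from 7 and comes back to the route at 14. Purchasable methyl 2-(3,5-dihydroxyphenyl)acetate is benzylated (BnBr, K2CO3, DMF) to methyl 2-[3,5-bis(benzyloxy)phenyl]acetate F1. Vilsmeier–Haack formylation (POCl3, DMF, 0 °C to 60 °C) at the position ortho to the side chain and para to a benzyloxy group should give methyl 2-[3,5-bis(benzyloxy)-2-formylphenyl]acetate F2. Claisen–Schmidt condensation of F2 with 7 (KOH, EtOH/H2O, rt), which also saponifies the methyl ester, should give the 2'-hydroxychalcone (E)-2-{3,5-bis(benzyloxy)-2-[3-[4-(benzyloxy)-2-hydroxy-6-methylphenyl]-3-oxoprop-1-en-1-yl]phenyl}acetic acid F3. Oxidative cyclisation (cat. I2, DMSO, 120 °C) then closes ring B and gives acid 14, from which steps 8 to 10 follow unchanged.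

Step 8: the basic dienolate may enolise the acyl imidazole at its acidic benzylic CH2 instead of attacking the carbonyl, so that 14 is returned on work-up. The fallback avoids strong base, sets out from 14 and comes back at 19. (COCl)2 with cat. DMF in CH2Cl2 gives 2-{3,5-bis(benzyloxy)-2-[7-(benzyloxy)-5-methyl-4-oxo-4H-chromen-2-yl]phenyl}acetyl chloride F4. F4 should acylate the terminal carbon of 1-methoxy-1,3-bis(trimethylsilyloxy)buta-1,3-diene (CH2Cl2, −78 °C to rt, aqueous work-up) to give methyl 6-{3,5-bis(benzyloxy)-2-[7-(benzyloxy)-5-methyl-4-oxo-4H-chromen-2-yl]phenyl}-3,5-dioxohexanoate F5. DBU in toluene at 80 °C lactonises F5 to pyranone 19, so that step 9 is not needed.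

Step 1: bromination may also take place between the two benzyloxy groups or twice, giving a mixture that is hard to separate. The fallback is a directed ortho-metalation that sets out from 1 and comes back at 5. iPrNCO and Et3N in CH2Cl2 give 3,5-bis(benzyloxy)phenyl N-(propan-2-yl)carbamate F6. In situ N-silylation (TBSOTf, TMEDA), ortho-lithiation (n-BuLi, TMEDA, Et2O, −78 °C) between the carbamate and a benzyloxy group (the two such positions are equivalent) and a Me3SiCl quench should give 3,5-bis(benzyloxy)-2-(trimethylsilyl)phenyl N-(propan-2-yl)carbamate F7. Et2NH and DBU in MeCN at 40 °C cleave the carbamate to 3,5-bis(benzyloxy)-2-(trimethylsilyl)phenol F8, which PhNTf2 converts in the same pot into 5.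

Further compounds
F1 | step 6 | methyl 2-[3,5-bis(benzyloxy)phenyl]acetate | COC(=O)Cc1cc(OCc2ccccc2)cc(OCc2ccccc2)c1
F2 | step 6 | methyl 2-[3,5-bis(benzyloxy)-2-formylphenyl]acetate | COC(=O)Cc1cc(OCc2ccccc2)cc(OCc2ccccc2)c1C=O
F3 | step 6 | (E)-2-{3,5-bis(benzyloxy)-2-[3-[4-(benzyloxy)-2-hydroxy-6-methylphenyl]-3-oxoprop-1-en-1-yl]phenyl}acetic acid | OC(=O)Cc1cc(OCc2ccccc2)cc(OCc2ccccc2)c1/C=C/C(=O)c1c(C)cc(OCc2ccccc2)cc1O
F4 | step 8 | 2-{3,5-bis(benzyloxy)-2-[7-(benzyloxy)-5-methyl-4-oxo-4H-chromen-2-yl]phenyl}acetyl chloride | O=C(Cl)Cc1cc(OCc2ccccc2)cc(OCc2ccccc2)c1-c1cc(=O)c2c(C)cc(OCc3ccccc3)cc2o1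
F5 | step 8 | methyl 6-{3,5-bis(benzyloxy)-2-[7-(benzyloxy)-5-methyl-4-oxo-4H-chromen-2-yl]phenyl}-3,5-dioxohexanoate | COC(=O)CC(=O)CC(=O)Cc1cc(OCc2ccccc2)cc(OCc2ccccc2)c1-c1cc(=O)c2c(C)cc(OCc3ccccc3)cc2o1
F6 | step 1 | 3,5-bis(benzyloxy)phenyl N-(propan-2-yl)carbamate | CC(C)NC(=O)Oc1cc(OCc2ccccc2)cc(OCc2ccccc2)c1
F7 | step 1 | 3,5-bis(benzyloxy)-2-(trimethylsilyl)phenyl N-(propan-2-yl)carbamate | CC(C)NC(=O)Oc1cc(OCc2ccccc2)cc(OCc2ccccc2)c1[Si](C)(C)C
F8 | step 1 | 3,5-bis(benzyloxy)-2-(trimethylsilyl)phenol | Oc1cc(OCc2ccccc2)cc(OCc2ccccc2)c1[Si](C)(C)C
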